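## Analysis of the target

The target 31 is an isoflavanone: a chroman-4-one (ring A fused to the dihydropyranone ring C, atoms O1, C2, C3, C4, C4a to C8a) that carries ring B at C3. Ring A is the 5,7-dihydroxy ring. Ring B is a 2',4'-dihydroxyphenyl group whose C3', the carbon between its two oxygens, bears a (2E)-7-hydroxy-3,7-dimethyloct-2-enyl chain, i.e. a geranyl group with its distal double bond hydrated. The only stereocentre is C3 (S); the E C2''=C3'' double bond is remote from it and independent of it. The C3 hydrogen is both alpha to the C4 carbonyl and benzylic to an electron-rich ring, so the configuration is lost by enolisation under base and under strong protic acid. Other sensitive points are the ortho-allyl phenol motif of ring B (acid closes a 2'- or 4'-oxygen onto C3''), the tertiary C7'' alcohol (ionisation) and, at the C4 carbinol oxidation level, the 2'-oxygen, which under acid traps a C4 cation as a pterocarpan. The difficulty is therefore not the skeleton but making C3 as one enantiomer and keeping it through ring closure and deprotection. The strategy rests on ring C being an alkyl aryl ether: the O1–C8a bond can be formed after C3 is set, on a compound in which C4 is still a carbinol and C3 has no acidic hydrogen. The C2–C3–C4 unit of that compound (primary alcohol, aryl-bearing methine, benzylic carbinol) is the reduced form of an aldol adduct.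

## Retrosynthetic reasoning

**Protecting groups, 31 from 30 from 29.** The four phenols are carried as methoxymethyl (MOM) ethers, because these direct the two lithiations on ring B and withstand organolithiums, borohydride, carbonate at 110 °C and the final oxidation. The tertiary hydroxyl is carried as a triethylsilyl (TES) ether. Mineral acid strong enough to hydrolyse aryl MOM ethers would also enolise the alpha-aryl ketone, since both processes are acid-catalysed to a similar degree. The MOM groups of ketone 29 are therefore removed by Lewis-acid-assisted acetal exchange with a thiol, giving silyl ether 30. The silyl ether, which shields C7'' from ionisation during that step, is removed last with buffered fluoride to give 31.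

**C4 carbonyl, 29 from 28.** The ketone is obtained by oxidising the C4 carbinol of chromanol 28. Placing this oxidation three steps from the end means every carbon–carbon and carbon–oxygen bond-forming step runs on material whose C3 cannot enolise. The forward reaction must be non-basic and must not touch the alkene.

**O1–C8a bond, 28 from 27.** This is the key disconnection. Cutting the aryl ether bond rather than O1–C2 turns ring A into a simple ortho-bromo aryl unit and leaves the aliphatic part as a 1,3-diol, 27. The forward reaction is a copper-catalysed etherification that must use the primary hydroxyl and leave the secondary one alone. Ring size guarantees this, since the C4 oxygen could only close a four-membered ring.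

**C3–C4 bond, 27 from 26 from 19 and 23.** Diol 27 is the reduction product of beta-hydroxy imide 26, and 26 is the syn aldol adduct of arylacetyl imide 19 with aldehyde 23. This places the only stereocentre that matters, C3, under auxiliary control in a well-understood transition state. Auxiliary 17 must be the (4R)-benzyl oxazolidinone. A (4S)-benzyl imide gives a 2S acyl centre in its boron syn aldol, so the (4R) imide gives 2R in 26. On reduction of the acyl carbon to CH2OH the two carbon substituents at that centre swap priority, so the same arrangement in space is S at C3 of 27, 28 and 31. The C4 configuration (R, syn) does not matter for the target because C4 is oxidised later.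

**Ring A aldehyde, 23 from 22 from 20.** The formyl carbon is cut from the ring. 5-Bromoresorcinol 20 is formylated at the position para to one hydroxyl and ortho to the other, next to bromine, to give 22. Both phenols are then capped to give 23. The bromine needed for the key step is thus present from the start.

**Arylacetyl unit, 19 from 16 and 17, 16 from 14 from 12.** The imide N–C bond is cut to acid 16 and auxiliary 17. The acid comes from primary alcohol 14 by oxidation. The two-carbon arm of 14 is attached at C1' by hydroxyethylation of aryllithium 13, generated from arene 12 at the only remaining position ortho to a MOM-oxy group. This uses the same directing groups twice and avoids electrophilic halogenation, which the side-chain alkene would not tolerate.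

**C3'–C1'' bond, 12 from 9 and 7, 9 from 8.** The bond between ring B and the chain is cut. The carbon between the two MOM-oxy groups of 9 is the most acidic on the ring, so lithiation there (10), transmetalation to copper (11) and allylation with bromide 7 place the chain unambiguously between the two oxygens. Compound 9 is the bis-MOM ether of resorcinol 8.

**Side chain, 7 from 5 from 4 from 3 from 1.** Bromide 7 is derived from geranyl acetate 1, which already holds the E double bond and the full carbon chain. The only change to the skeleton is Markovnikov hydration of the distal alkene, which is selective because the other alkene is deactivated by the allylic acetate (organomercurial 2, alcohol 3). Silylation (4), acetate removal (5) and conversion of the allylic alcohol via mesylate 6 to bromide 7 complete the fragment.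

## Alternatives that were turned down

**Alternative 1:** The side chain is disconnected at C1''–C2'' and at the C3''–methyl bond and attached to a finished chromanol. In the forward direction, zirconium-catalysed syn methylalumination of alkyne A2 creates the C3''–methyl bond and an alkenyl–aluminium bond. That bond is coupled under zerovalent palladium with benzylic chloride A3 to give A1.

- For it: the route is convergent, the E geometry follows from syn carbometalation, and the chain's functional groups are not carried through the core synthesis. On convergence and on suitability for chain analogues it is stronger than the chosen route.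
- Against it: the E alkene is not a problem here, since geranyl acetate 1 supplies it. A3 is a benzylic chloride flanked by two alkoxy groups and should ionise very easily. The coupling exposes a late intermediate with five acetal groups to an excess of a strongly Lewis acidic organoaluminium reagent. It does nothing for C3 or ring C, which would still have to be made, and it adds steps for the C3' hydroxymethyl group, its chlorination and a C4 silyl ether.
- In its place the chosen route offers alkene geometry from the pool, one copper-mediated allylation on a simple arene, and no Lewis acidic organometallic near the acetals.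

**Alternative 2:** Ring B is disconnected at four carbon–carbon bonds and built on a chroman that already holds the stereocentres. Irradiation of diazo ketone A5 causes Wolff rearrangement to a vinylketene. This adds to siloxyalkyne A6 by [2+2] cycloaddition, and four-electron ring opening, six-electron electrocyclisation and tautomerisation give phenol A4.

- For it: the substitution pattern of ring B follows from the mechanism, and the 2'-hydroxyl and 4'-silyloxy group emerge differentiated. That differentiation is a real advantage the chosen route lacks, although the chosen route never needs it.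
- Against it: ring B is a 2-substituted resorcinol, and resorcinol 8 is lithiated exactly at that position, so the ring can be bought rather than built. In A5 the C3 hydrogen is gamma to an enone carbonyl, with leaving groups on C2 and C4, which invites epimerisation and vinylogous elimination. A6 is a skipped enynyl silyl ether that is easily isomerised. The C3 stereocentre still needs a separate method on a chroman bearing an alkenyl group. The aryl silyl ethers must later come off at the ketone stage under fluoride, which is basic.
- It is much the longest of the options. The chosen route offers a commercial ring B and a C3 centre set by a standard aldol.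

**Alternative 3:** Ring A is disconnected at C4a–C5 and C8–C8a and built last. Diene A9 adds across the brominated double bond of dihydropyranone A8, and loss of hydrogen bromide and methanol aromatises the new ring to give A7.

- For it: ring A arrives with both phenols free, the endgame is short, and the regiochemistry follows from the polarity of the diene. On protecting-group economy for ring A it is stronger than the chosen route.
- Against it: C3 of A8 is alpha to a ketone and benzylic from the start. It must survive the bromination that makes A8, the addition of the diene and an aromatisation that releases hydrogen bromide, so it has three chances to enolise. The double bond of A8 belongs to a vinylogous ester and is a weak acceptor. No simple enantioselective access to the 3-aryl dihydropyranone is apparent.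
- In its place the chosen route offers configurational safety: C3 stays non-enolisable until the ketone is made three steps from the end, and from then on sees only buffered or Lewis acidic reagents.

Key step: step 14

Conventions: chroman numbering for rings A and C, primed numbers for ring B, doubly primed numbers for the chain. MOM = methoxymethyl, TES = triethylsilyl. ArB = 3-[(2E)-3,7-dimethyl-7-(triethylsilyloxy)oct-2-en-1-yl]-2,4-bis(methoxymethoxy)phenyl.
Assumption: auxiliary 17, geranyl acetate 1, resorcinol 8, 5-bromoresorcinol 20 and all reagents are taken as commercial; the C3 configuration read from the structure is S.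

## Route

Step 1
Reactants: 1 geranyl acetate
Product: 3 (2E)-7-hydroxy-3,7-dimethyloct-2-en-1-yl acetate, via organomercurial acetate 2 (not isolated)
Conditions: Hg(OAc)2 (1.0 equiv), THF/H2O 1:1, 20 °C; then aq NaOH, NaBH4, 0 °C
Reagents that add atoms: water, SMILES O
Why: Oxymercuration–demercuration (Markovnikov hydration). The distal C6=C7 alkene is the more electron-rich one because the C2=C3 alkene is deactivated by the allylic acetate, so one equivalent of divalent mercury adds there and water enters at the tertiary carbon; NaBH4 then replaces mercury by hydrogen and the E alkene is not touched.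

Step 2
Reactants: 3 (2E)-7-hydroxy-3,7-dimethyloct-2-en-1-yl acetate
Product: 4 (2E)-3,7-dimethyl-7-(triethylsilyloxy)oct-2-en-1-yl acetate
Conditions: TESOTf, 2,6-lutidine, CH2Cl2, −78 to 0 °C
Reagents that add atoms: triethylsilyl triflate, SMILES CC[Si](CC)(CC)OS(=O)(=O)C(F)(F)F
Why: Silylation of a hindered tertiary alcohol with a silyl triflate and a non-nucleophilic base. The ether protects the hydroxyl from the organolithium, boron triflate and mesylation steps to come.

Step 3
Reactants: 4 (2E)-3,7-dimethyl-7-(triethylsilyloxy)oct-2-en-1-yl acetate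
Product: 5 (2E)-3,7-dimethyl-7-(triethylsilyloxy)oct-2-en-1-ol
Conditions: K2CO3, MeOH, 0 to 20 °C
Reagents that add atoms: none
Why: Base-catalysed transesterification of the primary acetate with methanol. The hindered tertiary silyl ether should be stable to carbonate in methanol.

Step 4
Reactants: 5 (2E)-3,7-dimethyl-7-(triethylsilyloxy)oct-2-en-1-ol
Product: 7 (2E)-1-bromo-3,7-dimethyl-7-(triethylsilyloxy)oct-2-ene, via allylic mesylate 6 (not isolated)
Conditions: MsCl, Et3N, THF, −40 °C; then LiBr, THF, −40 to 0 °C
Reagents that add atoms: lithium bromide, SMILES [Li+].[Br-]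
Why: Mesylation followed by SN2 displacement with bromide. The low temperature and absence of HBr should prevent allylic transposition, E/Z loss and cleavage of the silyl ether.

Step 5
Reactants: 8 resorcinol
Product: 9 1,3-bis(methoxymethoxy)benzene
Conditions: MOMCl, i-Pr2NEt, CH2Cl2, 0 to 20 °C
Reagents that add atoms: chloromethyl methyl ether, SMILES COCCl
Why: O-alkylation of both phenols to the acetals. These serve as protecting groups and as directing groups for the two lithiations.

Step 6
Reactants: 9 1,3-bis(methoxymethoxy)benzene; 7 (2E)-1-bromo-3,7-dimethyl-7-(triethylsilyloxy)oct-2-ene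
Product: 12 2-[(2E)-3,7-dimethyl-7-(triethylsilyloxy)oct-2-en-1-yl]-1,3-bis(methoxymethoxy)benzene, via 2,6-bis(methoxymethoxy)phenyllithium 10 (not isolated), via 2,6-bis(methoxymethoxy)phenylcopper 11 (not isolated)
Conditions: n-BuLi, THF, 0 to 20 °C; CuI (1.0 equiv), −40 °C; then 7, −40 to 20 °C
Reagents that add atoms: none
Why: Directed ortho-metalation removes the hydrogen between the two MOM-oxy groups, which is the most acidic and is coordinated from both sides. The arylcopper then allylates the primary bromide at its alpha carbon (SN2), so the chain should arrive linear with the E geometry kept.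

Step 7
Reactants: 12 2-[(2E)-3,7-dimethyl-7-(triethylsilyloxy)oct-2-en-1-yl]-1,3-bis(methoxymethoxy)benzene
Product: 14 2-ArB-ethan-1-ol, via ring-B aryllithium 13 (not isolated)
Conditions: n-BuLi, TMEDA, THF, −20 to 0 °C; ethylene oxide, −78 to 20 °C; H2O
Reagents that add atoms: ethylene oxide, SMILES C1CO1
Why: Second directed ortho-metalation. With C2 blocked, the only sites ortho to a MOM-oxy group are C4 and C6, which are equivalent, so one aryllithium forms; it opens the epoxide to give the two-carbon alcohol.

Step 8
Reactants: 14 2-ArB-ethan-1-ol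
Product: 16 ArB-acetic acid, via ArB-acetaldehyde 15 (not isolated)
Conditions: TEMPO (cat.), PhI(OAc)2, MeCN/H2O, 20 °C
Reagents that add atoms: water, SMILES O
Why: Oxoammonium-mediated oxidation of the primary alcohol to the aldehyde and, through its hydrate, to the acid in one flask. The oxidant should leave the trisubstituted alkene, the acetals and the silyl ether alone.

Step 9
Reactants: 16 ArB-acetic acid; 17 (4R)-4-benzyl-1,3-oxazolidin-2-one
Product: 19 (4R)-4-benzyl-3-(ArB-acetyl)-1,3-oxazolidin-2-one, via mixed pivalic anhydride 18 (not isolated)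
Conditions: PivCl, Et3N, THF, −20 °C; then LiCl, 17, −20 to 20 °C
Reagents that add atoms: none
Why: N-acylation through a mixed anhydride. The LiCl-activated oxazolidinone attacks the less hindered arylacetyl carbonyl, and the low temperature limits ketene formation from the arylacetyl unit.

Step 10
Reactants: 20 5-bromoresorcinol
Product: 22 2-bromo-4,6-dihydroxybenzaldehyde, via aryl iminium chloride 21 (not isolated)
Conditions: POCl3, DMF, MeCN, −15 to 20 °C; then H2O, 50 °C
Reagents that add atoms: N,N-dimethylformamide, SMILES CN(C)C=O; water, SMILES O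
Why: Vilsmeier–Haack formylation. The chloroiminium ion attacks the position para to one hydroxyl and ortho to the other, as it does in resorcinol and orcinol, in preference to the position flanked by both hydroxyls; hydrolysis of the iminium salt gives the aldehyde.

Step 11
Reactants: 22 2-bromo-4,6-dihydroxybenzaldehyde
Product: 23 2-bromo-4,6-bis(methoxymethoxy)benzaldehyde
Conditions: MOMCl (excess), i-Pr2NEt, CH2Cl2, 0 to 20 °C
Reagents that add atoms: chloromethyl methyl ether, SMILES COCCl
Why: O-alkylation of both phenols. The excess of reagent is there to cap the hydroxyl that is hydrogen-bonded to the aldehyde.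

Step 12
Reactants: 19 (4R)-4-benzyl-3-(ArB-acetyl)-1,3-oxazolidin-2-one; 23 2-bromo-4,6-bis(methoxymethoxy)benzaldehyde
Product: 26 (4R)-4-benzyl-3-[(2R,3R)-2-ArB-3-[2-bromo-4,6-bis(methoxymethoxy)phenyl]-3-hydroxypropanoyl]-1,3-oxazolidin-2-one, via Z dibutylboron enolate 24 (not isolated), via dibutylboron aldolate 25 (not isolated)
Conditions: Bu2BOTf, i-Pr2NEt, CH2Cl2, −78 to 0 °C; 23, −78 to 0 °C; then pH 7 buffer, MeOH, H2O2, 0 °C
Reagents that add atoms: none
Why: Evans syn aldol. Soft enolisation gives the Z boron enolate, which reacts through a Zimmerman–Traxler chair with the auxiliary carbonyl turned away from the enolate oxygen, so the benzyl group of the (4R) auxiliary blocks one face and sets the alpha carbon as 2R (the future S-C3) and the carbinol as 3R (syn). Oxidative work-up releases boron from the aldolate.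

Step 13
Reactants: 26 the syn aldol adduct
Product: 27 (1R,2S)-2-ArB-1-[2-bromo-4,6-bis(methoxymethoxy)phenyl]propane-1,3-diol
Conditions: LiBH4, MeOH (1 equiv), THF, 0 °C
Reagents that add atoms: none
Why: Reductive cleavage of the N-acyl oxazolidinone by hydride attack at the exocyclic carbonyl, which releases the auxiliary. The aryl bromide, acetals and silyl ether are inert, and once the acyl carbon is CH2OH the C3 hydrogen is no longer acidic.

Step 14
Reactants: 27 (1R,2S)-2-ArB-1-[2-bromo-4,6-bis(methoxymethoxy)phenyl]propane-1,3-diol
Product: 28 (3S,4R)-3-ArB-5,7-bis(methoxymethoxy)-3,4-dihydro-2H-chromen-4-ol (3,4-trans)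
Conditions: CuI (10 mol %), 3,4,7,8-tetramethyl-1,10-phenanthroline (20 mol %), Cs2CO3, toluene, 110 °C, argon
Reagents that add atoms: none
Why: Intramolecular Ullmann-type O-arylation, i.e. copper-catalysed coupling of an aliphatic alcohol with an aryl bromide, a known way to close chromans. Cs2CO3 and ligand-bound monovalent copper convert the primary C2 hydroxyl into a copper alkoxide; oxidative addition of the neighbouring C8a–Br bond gives a seven-membered trivalent copper aryl alkoxide, and reductive elimination forms O1–C8a and returns monovalent copper. Ring C closes as a six-membered ring by attack of the chain oxygen on the ipso carbon, formally a 6-exo closure with the aromatic bond outside the new ring. No stereocentre is formed, and C3 and C4 keep their aldol configuration because no bond at either is made or broken and, with C4 a carbinol, there is no acidic C3 hydrogen for the carbonate to remove. The selectivity required is primary over secondary hydroxyl, and the substrate secures it: the C4 oxygen could only close a four-membered ring, the C2 oxygen a six-membered one. The bromide has one ortho substituent and is meta to both MOM-oxy groups, so oxidative addition is not slowed electronically, and the acetals, silyl ether and alkene are inert to carbonate and copper in toluene. Air is excluded so that copper does not oxidise the benzylic carbinol, and moderate dilution disfavours intermolecular etherification.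

Step 15
Reactants: 28 (3S,4R)-3-ArB-5,7-bis(methoxymethoxy)-3,4-dihydro-2H-chromen-4-ol
Product: 29 (3S)-3-ArB-5,7-bis(methoxymethoxy)-2,3-dihydro-4H-chromen-4-one
Conditions: Dess–Martin periodinane, NaHCO3, CH2Cl2, 0 to 20 °C
Reagents that add atoms: none
Why: Dess–Martin oxidation of the benzylic secondary alcohol under buffered, non-basic conditions. C3 becomes enolisable only here, so amine bases are avoided in reaction and work-up.

Step 16
Reactants: 29 (3S)-3-ArB-5,7-bis(methoxymethoxy)-2,3-dihydro-4H-chromen-4-one
Product: 30 (3S)-3-{3-[(2E)-3,7-dimethyl-7-(triethylsilyloxy)oct-2-en-1-yl]-2,4-dihydroxyphenyl}-5,7-dihydroxy-2,3-dihydro-4H-chromen-4-one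
Conditions: ZnBr2, n-PrSH, CH2Cl2, 0 °C, short reaction time
Reagents that add atoms: none
Why: Lewis-acid-assisted acetal exchange. Zinc binds the acetal oxygens and the thiol attacks the OCH2O carbon, so the four phenols should be freed quickly at 0 °C without a protic acid strong enough to enolise the ketone or protonate the alkene; the hindered tertiary silyl ether is expected to persist and to shield C7''.

Step 17
Reactants: 30 the triethylsilyl ether of the target
Product: 31 (3S)-5,7-dihydroxy-3-{2,4-dihydroxy-3-[(2E)-7-hydroxy-3,7-dimethyloct-2-en-1-yl]phenyl}-2,3-dihydro-4H-chromen-4-one (target)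
Conditions: HF·pyridine, pyridine, THF, 0 to 20 °C
Reagents that add atoms: none
Why: Fluoride-mediated desilylation in a buffered, weakly acidic medium. Neither enolisation at C3 nor reaction of the ortho-allyl phenol is expected under these conditions.

## Compound list

1 | geranyl acetate, (2E)-3,7-dimethylocta-2,6-dien-1-yl acetate | CC(C)=CCC/C(C)=C/COC(C)=O | starting material
2 | (2E)-6-(acetoxymercurio)-7-hydroxy-3,7-dimethyloct-2-en-1-yl acetate | CC(=O)OC/C=C(\C)CCC([Hg]OC(C)=O)C(C)(C)O | intermediate
3 | (2E)-7-hydroxy-3,7-dimethyloct-2-en-1-yl acetate | CC(=O)OC/C=C(\C)CCCC(C)(C)O | intermediate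
4 | (2E)-3,7-dimethyl-7-(triethylsilyloxy)oct-2-en-1-yl acetate | CC(=O)OC/C=C(\C)CCCC(C)(C)O[Si](CC)(CC)CC | intermediate
5 | (2E)-3,7-dimethyl-7-(triethylsilyloxy)oct-2-en-1-ol | OC/C=C(\C)CCCC(C)(C)O[Si](CC)(CC)CC | intermediate
6 | (2E)-3,7-dimethyl-7-(triethylsilyloxy)oct-2-en-1-yl methanesulfonate | CS(=O)(=O)OC/C=C(\C)CCCC(C)(C)O[Si](CC)(CC)CC | intermediate
7 | (2E)-1-bromo-3,7-dimethyl-7-(triethylsilyloxy)oct-2-ene | BrC/C=C(\C)CCCC(C)(C)O[Si](CC)(CC)CC | intermediate
8 | resorcinol | Oc1cccc(O)c1 | starting material
9 | 1,3-bis(methoxymethoxy)benzene | COCOc1cccc(OCOC)c1 | intermediate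
10 | 2,6-bis(methoxymethoxy)phenyllithium | [Li]c1c(OCOC)cccc1OCOC | intermediate
11 | 2,6-bis(methoxymethoxy)phenylcopper | [Cu]c1c(OCOC)cccc1OCOC | intermediate
12 | 2-[(2E)-3,7-dimethyl-7-(triethylsilyloxy)oct-2-en-1-yl]-1,3-bis(methoxymethoxy)benzene | C/C(=C\Cc1c(OCOC)cccc1OCOC)CCCC(C)(C)O[Si](CC)(CC)CC | intermediate
13 | {3-[(2E)-3,7-dimethyl-7-(triethylsilyloxy)oct-2-en-1-yl]-2,4-bis(methoxymethoxy)phenyl}lithium | C/C(=C\Cc1c(OCOC)ccc([Li])c1OCOC)CCCC(C)(C)O[Si](CC)(CC)CC | intermediate
14 | 2-{3-[(2E)-3,7-dimethyl-7-(triethylsilyloxy)oct-2-en-1-yl]-2,4-bis(methoxymethoxy)phenyl}ethan-1-ol | C/C(=C\Cc1c(OCOC)ccc(CCO)c1OCOC)CCCC(C)(C)O[Si](CC)(CC)CC | intermediate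
15 | {3-[(2E)-3,7-dimethyl-7-(triethylsilyloxy)oct-2-en-1-yl]-2,4-bis(methoxymethoxy)phenyl}acetaldehyde | C/C(=C\Cc1c(OCOC)ccc(CC=O)c1OCOC)CCCC(C)(C)O[Si](CC)(CC)CC | intermediate
16 | {3-[(2E)-3,7-dimethyl-7-(triethylsilyloxy)oct-2-en-1-yl]-2,4-bis(methoxymethoxy)phenyl}acetic acid | C/C(=C\Cc1c(OCOC)ccc(CC(=O)O)c1OCOC)CCCC(C)(C)O[Si](CC)(CC)CC | intermediate
17 | (4R)-4-benzyl-1,3-oxazolidin-2-one | O=C1N[C@H](Cc2ccccc2)CO1 | starting material
18 | mixed anhydride of acid 16 with pivalic acid | C/C(=C\Cc1c(OCOC)ccc(CC(=O)OC(=O)C(C)(C)C)c1OCOC)CCCC(C)(C)O[Si](CC)(CC)CC | intermediate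
19 | (4R)-4-benzyl-3-(ArB-acetyl)-1,3-oxazolidin-2-one | C/C(=C\Cc1c(OCOC)ccc(CC(=O)N2C(=O)OC[C@H]2Cc2ccccc2)c1OCOC)CCCC(C)(C)O[Si](CC)(CC)CC | intermediate
20 | 5-bromoresorcinol | Oc1cc(O)cc(Br)c1 | starting material
21 | (2-bromo-4,6-dihydroxybenzylidene)dimethyliminium chloride | C[N+](C)=Cc1c(O)cc(O)cc1Br.[Cl-] | intermediate
22 | 2-bromo-4,6-dihydroxybenzaldehyde | O=Cc1c(O)cc(O)cc1Br | intermediate
23 | 2-bromo-4,6-bis(methoxymethoxy)benzaldehyde | COCOc1cc(Br)c(C=O)c(OCOC)c1 | intermediate
24 | Z dibutylboron enolate of imide 19 | C/C(=C\Cc1c(OCOC)ccc(/C=C(\OB(CCCC)CCCC)N2C(=O)OC[C@H]2Cc2ccccc2)c1OCOC)CCCC(C)(C)O[Si](CC)(CC)CC | intermediate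
25 | dibutylboron aldolate of 26 (O-boron at the carbinol oxygen) | C/C(=C\Cc1c(OCOC)ccc([C@H]([C@@H](OB(CCCC)CCCC)c2c(Br)cc(OCOC)cc2OCOC)C(=O)N2C(=O)OC[C@H]2Cc2ccccc2)c1OCOC)CCCC(C)(C)O[Si](CC)(CC)CC | intermediate
26 | (4R)-4-benzyl-3-[(2R,3R)-2-ArB-3-[2-bromo-4,6-bis(methoxymethoxy)phenyl]-3-hydroxypropanoyl]-1,3-oxazolidin-2-one | C/C(=C\Cc1c(OCOC)ccc([C@H]([C@@H](O)c2c(Br)cc(OCOC)cc2OCOC)C(=O)N2C(=O)OC[C@H]2Cc2ccccc2)c1OCOC)CCCC(C)(C)O[Si](CC)(CC)CC | intermediate
27 | (1R,2S)-2-ArB-1-[2-bromo-4,6-bis(methoxymethoxy)phenyl]propane-1,3-diol | C/C(=C\Cc1c(OCOC)ccc([C@H]([C@@H](O)c2c(Br)cc(OCOC)cc2OCOC)CO)c1OCOC)CCCC(C)(C)O[Si](CC)(CC)CC | intermediate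
28 | (3S,4R)-3-ArB-5,7-bis(methoxymethoxy)-3,4-dihydro-2H-chromen-4-ol | C/C(=C\Cc1c(OCOC)ccc([C@H]2COc3cc(OCOC)cc(OCOC)c3[C@@H]2O)c1OCOC)CCCC(C)(C)O[Si](CC)(CC)CC | intermediate
29 | (3S)-3-ArB-5,7-bis(methoxymethoxy)-2,3-dihydro-4H-chromen-4-one | C/C(=C\Cc1c(OCOC)ccc([C@H]2COc3cc(OCOC)cc(OCOC)c3C2=O)c1OCOC)CCCC(C)(C)O[Si](CC)(CC)CC | intermediate
30 | (3S)-3-{3-[(2E)-3,7-dimethyl-7-(triethylsilyloxy)oct-2-en-1-yl]-2,4-dihydroxyphenyl}-5,7-dihydroxy-2,3-dihydro-4H-chromen-4-one | C/C(=C\Cc1c(O)ccc([C@H]2COc3cc(O)cc(O)c3C2=O)c1O)CCCC(C)(C)O[Si](CC)(CC)CC | intermediate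
31 | (3S)-5,7-dihydroxy-3-{2,4-dihydroxy-3-[(2E)-7-hydroxy-3,7-dimethyloct-2-en-1-yl]phenyl}-2,3-dihydro-4H-chromen-4-one | C/C(=C\Cc1c(O)ccc([C@H]2COc3cc(O)cc(O)c3C2=O)c1O)CCCC(C)(C)O | target

## Step count and least certain steps

Total: 17 steps. Longest linear sequence: 14 steps from geranyl acetate 1 (steps 1–4, 6–9, 12–17).

**Step 14 (key step).** The likely failures are slow oxidative addition at the ortho-substituted bromide, so that prolonged heating with carbonate leads to reductive loss of bromine, and copper-mediated oxidation of the benzylic carbinol if air enters. Fallback: form the other ether bond of ring C, O1–C2. Setting out from diol 27, Miyaura borylation (B2pin2, Pd(dppf)Cl2, KOAc, dioxane, 85 °C) should give the pinacol boronate F1. Oxidation (NaBO3·4H2O, THF/H2O) should give the phenol F2. Mitsunobu closure (PPh3, DIAD, THF, 0 °C) through the primary alcohol, which is activated ahead of the secondary one, should then give chromanol 28, where the route is rejoined.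

**Step 12.** The aldehyde is electron-rich and has two ortho substituents, so addition may be slow, the aldol may revert on warming or in work-up, and the boron triflate may strip MOM groups. Fallback: a magnesium-catalysed direct aldol with silyl trapping, which is suited to non-enolisable aromatic aldehydes, is made irreversible by silylation and gives the anti adduct. This is acceptable because C4 is oxidised later.
- Setting out from acid 16, acylation of (4S)-4-benzyl-1,3-oxazolidin-2-one as in step 9 gives the (4S) imide F3. The opposite auxiliary is used because a magnesium-chelated enolate exposes the other face.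
- MgCl2 (cat.), Et3N and Me3SiCl in ethyl acetate at 20 °C with aldehyde 23 should give the anti adduct trimethylsilyl ether F4.
- LiBH4 should give the silyloxy alcohol F5, and K2CO3 in MeOH the anti diol F6.
- The conditions of step 14 should give the cis chromanol F7, and Dess–Martin oxidation gives ketone 29, where the route is rejoined.

**Step 7.** Aryllithium 13 is hindered and internally chelated, so opening of the epoxide may be slow, and on warming proton transfer from the benzylic-allylic CH2 may quench it. Fallback: use a more reactive electrophile and build the second carbon separately. Setting out from arene 12, the same lithiation followed by DMF should give the aldehyde F8. Wittig methylenation (Ph3PCH3Br, KOt-Bu, THF) should give the styrene F9. Hydroboration with 9-BBN, which selects the monosubstituted alkene over the trisubstituted one, then NaBO3 oxidation, gives alcohol 14, where the route is rejoined.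

**Step 16.** With the ketone in place, the Lewis acid may promote enolisation and erode the C3 configuration, the thiol may add to the C4 carbonyl, or a freed ortho phenol may cyclise onto the C2''=C3'' alkene. Partial loss of the silyl ether would be harmless, because it only anticipates step 17. Fallback: exchange the acetals for silyl groups without acid. Setting out from ketone 29, Me3SiOTf with 2,2'-bipyridyl in CH2Cl2 at 0 °C should convert the four aryl MOM ethers into the aryl trimethylsilyl ethers F10. Neutral aqueous methanol should then hydrolyse these to tetraphenol 30, where the route is rejoined.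

## Further compounds

F1 | step 14 | (1R,2S)-2-ArB-1-[2,4-bis(methoxymethoxy)-6-(4,4,5,5-tetramethyl-1,3,2-dioxaborolan-2-yl)phenyl]propane-1,3-diol | C/C(=C\Cc1c(OCOC)ccc([C@H]([C@@H](O)c2c(B3OC(C)(C)C(C)(C)O3)cc(OCOC)cc2OCOC)CO)c1OCOC)CCCC(C)(C)O[Si](CC)(CC)CC
F2 | step 14 | (1R,2S)-2-ArB-1-[2-hydroxy-4,6-bis(methoxymethoxy)phenyl]propane-1,3-diol | C/C(=C\Cc1c(OCOC)ccc([C@H]([C@@H](O)c2c(O)cc(OCOC)cc2OCOC)CO)c1OCOC)CCCC(C)(C)O[Si](CC)(CC)CC
F3 | step 12 | (4S)-4-benzyl-3-(ArB-acetyl)-1,3-oxazolidin-2-one | C/C(=C\Cc1c(OCOC)ccc(CC(=O)N2C(=O)OC[C@@H]2Cc2ccccc2)c1OCOC)CCCC(C)(C)O[Si](CC)(CC)CC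
F4 | step 12 | (4S)-4-benzyl-3-[(2R,3S)-2-ArB-3-[2-bromo-4,6-bis(methoxymethoxy)phenyl]-3-(trimethylsilyloxy)propanoyl]-1,3-oxazolidin-2-one | C/C(=C\Cc1c(OCOC)ccc([C@H]([C@H](O[Si](C)(C)C)c2c(Br)cc(OCOC)cc2OCOC)C(=O)N2C(=O)OC[C@@H]2Cc2ccccc2)c1OCOC)CCCC(C)(C)O[Si](CC)(CC)CC
F5 | step 12 | (2S,3S)-2-ArB-3-[2-bromo-4,6-bis(methoxymethoxy)phenyl]-3-(trimethylsilyloxy)propan-1-ol | C/C(=C\Cc1c(OCOC)ccc([C@H]([C@H](O[Si](C)(C)C)c2c(Br)cc(OCOC)cc2OCOC)CO)c1OCOC)CCCC(C)(C)O[Si](CC)(CC)CC
F6 | step 12 | (1S,2S)-2-ArB-1-[2-bromo-4,6-bis(methoxymethoxy)phenyl]propane-1,3-diol | C/C(=C\Cc1c(OCOC)ccc([C@H]([C@H](O)c2c(Br)cc(OCOC)cc2OCOC)CO)c1OCOC)CCCC(C)(C)O[Si](CC)(CC)CC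
F7 | step 12 | (3S,4S)-3-ArB-5,7-bis(methoxymethoxy)-3,4-dihydro-2H-chromen-4-ol | C/C(=C\Cc1c(OCOC)ccc([C@H]2COc3cc(OCOC)cc(OCOC)c3[C@H]2O)c1OCOC)CCCC(C)(C)O[Si](CC)(CC)CC
F8 | step 7 | 3-[(2E)-3,7-dimethyl-7-(triethylsilyloxy)oct-2-en-1-yl]-2,4-bis(methoxymethoxy)benzaldehyde | C/C(=C\Cc1c(OCOC)ccc(C=O)c1OCOC)CCCC(C)(C)O[Si](CC)(CC)CC
F9 | step 7 | 1-ethenyl-3-[(2E)-3,7-dimethyl-7-(triethylsilyloxy)oct-2-en-1-yl]-2,4-bis(methoxymethoxy)benzene | C/C(=C\Cc1c(OCOC)ccc(C=C)c1OCOC)CCCC(C)(C)O[Si](CC)(CC)CC
F10 | step 16 | (3S)-3-{3-[(2E)-3,7-dimethyl-7-(triethylsilyloxy)oct-2-en-1-yl]-2,4-bis(trimethylsilyloxy)phenyl}-5,7-bis(trimethylsilyloxy)-2,3-dihydro-4H-chromen-4-one | C/C(=C\Cc1c(O[Si](C)(C)C)ccc([C@H]2COc3cc(O[Si](C)(C)C)cc(O[Si](C)(C)C)c3C2=O)c1O[Si](C)(C)C)CCCC(C)(C)O[Si](CC)(CC)CC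
A1 | alternative 1 | tert-butyl{[(3S,4R)-3-ArB-5,7-bis(methoxymethoxy)-3,4-dihydro-2H-chromen-4-yl]oxy}dimethylsilane | C/C(=C\Cc1c(OCOC)ccc([C@H]2COc3cc(OCOC)cc(OCOC)c3[C@@H]2O[Si](C)(C)C(C)(C)C)c1OCOC)CCCC(C)(C)O[Si](CC)(CC)CC
A2 | alternative 1 | triethyl[(2-methylhept-6-yn-2-yl)oxy]silane | C#CCCCC(C)(C)O[Si](CC)(CC)CC
A3 | alternative 1 | tert-butyl{[(3S,4R)-3-[3-(chloromethyl)-2,4-bis(methoxymethoxy)phenyl]-5,7-bis(methoxymethoxy)-3,4-dihydro-2H-chromen-4-yl]oxy}dimethylsilane | ClCc1c(OCOC)ccc([C@H]2COc3cc(OCOC)cc(OCOC)c3[C@@H]2O[Si](C)(C)C(C)(C)C)c1OCOC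
A4 | alternative 2 | 6-[(3S,4S)-5,7-bis(tert-butyldimethylsilyloxy)-4-(triethylsilyloxy)-3,4-dihydro-2H-chromen-3-yl]-2-[(2E)-3,7-dimethyl-7-(triethylsilyloxy)oct-2-en-1-yl]-3-(triisopropylsilyloxy)phenol | C/C(=C\Cc1c(O[Si](C(C)C)(C(C)C)C(C)C)ccc([C@H]2COc3cc(O[Si](C)(C)C(C)(C)C)cc(O[Si](C)(C)C(C)(C)C)c3[C@H]2O[Si](CC)(CC)CC)c1O)CCCC(C)(C)O[Si](CC)(CC)CC
A5 | alternative 2 | (3E)-4-[(3S,4S)-5,7-bis(tert-butyldimethylsilyloxy)-4-(triethylsilyloxy)-3,4-dihydro-2H-chromen-3-yl]-1-diazobut-3-en-2-one | [N-]=[N+]=CC(=O)/C=C/[C@H]1COc2cc(O[Si](C)(C)C(C)(C)C)cc(O[Si](C)(C)C(C)(C)C)c2[C@H]1O[Si](CC)(CC)CC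
A6 | alternative 2 | {[(4E)-5,9-dimethyl-9-(triethylsilyloxy)dec-4-en-1-yn-1-yl]oxy}triisopropylsilane | C/C(=C\CC#CO[Si](C(C)C)(C(C)C)C(C)C)CCCC(C)(C)O[Si](CC)(CC)CC
A7 | alternative 3 | (3S)-3-{2,4-bis(tert-butyldimethylsilyloxy)-3-[(2E)-3,7-dimethyl-7-(triethylsilyloxy)oct-2-en-1-yl]phenyl}-5,7-dihydroxy-2,3-dihydro-4H-chromen-4-one | C/C(=C\Cc1c(O[Si](C)(C)C(C)(C)C)ccc([C@H]2COc3cc(O)cc(O)c3C2=O)c1O[Si](C)(C)C(C)(C)C)CCCC(C)(C)O[Si](CC)(CC)CC
A8 | alternative 3 | (3S)-5-bromo-3-{2,4-bis(tert-butyldimethylsilyloxy)-3-[(2E)-3,7-dimethyl-7-(triethylsilyloxy)oct-2-en-1-yl]phenyl}-2,3-dihydro-4H-pyran-4-one | C/C(=C\Cc1c(O[Si](C)(C)C(C)(C)C)ccc([C@H]2COC=C(Br)C2=O)c1O[Si](C)(C)C(C)(C)C)CCCC(C)(C)O[Si](CC)(CC)CC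
A9 | alternative 3 | 1-methoxy-1,3-bis(trimethylsilyloxy)buta-1,3-diene | COC(O[Si](C)(C)C)=CC(=C)O[Si](C)(C)C
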